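The tetrahydrofuran is traced back to a 1,4-oxathiane 4,4-dioxide in which SO2 bridges C3 and C4 of the target, so that the C2–O1–C5 ether with its cis aryl groups becomes the diequatorial 2,6-diaryl pattern of a chair. In one reversible operation water adds across both alkenes of a bis(arylidene) sulfonyldiacetate, forming O1–C2 and O1–C5, closing the six-membered ring and fixing the cis-diaryl relation thermodynamically. The precursor is the double Knoevenagel product of dimethyl sulfonyldiacetate with O-pivaloylsyringaldehyde; the acyloxy group makes the aryl rings less donating. Ramberg–Bäcklund contraction, hydrogenation anti to the aryl groups and LiAlH4 complete the all-cis target.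

Key step: step 3

Remarks on the chemistry (one line each):
- The target SMILES decodes as the meso (2S,3S,4R,5R) isomer, with both aryl groups and both hydroxymethyl groups on one face of the ring (all-cis); the structures of the key-step precursor and product were re-derived and needed no correction.
- The phenols are carried as pivalates rather than alkyl ethers: an acyloxy group para to the benzylic carbon is a weaker donor, which should favour the ring over the conjugated open form in step 3, and it is removed by LiAlH4 in the last step without an extra operation.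
- Dimethyl 2,2'-sulfonyldiacetate is assumed to be purchasable; the E,E geometry drawn for 5 (aryl trans to sulfonyl) is the expected one but does not matter, because step 3 is reversible.
- Numbering: oxathiane O1, C2, C3, S4, C5, C6; oxathiane C2/C6 become furan C2/C5 and oxathiane C3/C5 become furan C3/C4.

Step 1
Reactants: 1 syringaldehyde (4-hydroxy-3,5-dimethoxybenzaldehyde)
Product: 2 4-formyl-2,6-dimethoxyphenyl pivalate
Conditions: PivCl (1.2 equiv), Et3N (1.5 equiv), DMAP (cat.), CH2Cl2, 0 °C → rt
Reagents that add atoms: pivaloyl chloride, CC(C)(C)C(=O)Cl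
Why: DMAP-catalysed O-acylation of a phenol by an acid chloride (esterification), which the aldehyde tolerates and which creates no stereocenter.

Step 2
Reactants: 2 4-formyl-2,6-dimethoxyphenyl pivalate (2.1 equiv); 3 dimethyl 2,2'-sulfonyldiacetate
Product: 5 dimethyl (2E,2'E)-2,2'-sulfonylbis{3-[3,5-dimethoxy-4-(pivaloyloxy)phenyl]prop-2-enoate}, via mono-arylidene sulfone 4 (not isolated)
Conditions: piperidine (0.1 equiv), AcOH (0.3 equiv), toluene, reflux, Dean–Stark
Reagents that add atoms: none
Why: Double Knoevenagel condensation, in which each CH2 is acidified by sulfone and ester, azeotropic removal of water drives both dehydrations to the trisubstituted alkenes (aryl trans to the bulky sulfonyl group), and the acetic acid-buffered catalyst spares the hindered aryl pivalates.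

Step 3
Reactants: 5 dimethyl (2E,2'E)-2,2'-sulfonylbis{3-[3,5-dimethoxy-4-(pivaloyloxy)phenyl]prop-2-enoate}; 6 water
Product: 8 dimethyl (2R,3S,5R,6S)-2,6-bis[3,5-dimethoxy-4-(pivaloyloxy)phenyl]-1,4-oxathiane-3,5-dicarboxylate 4,4-dioxide (meso; all four substituents equatorial), via hydroxy sulfone 7 (not isolated)
Conditions: Cs2CO3 (0.2 equiv), H2O (10 equiv), MeCN, rt → 40 °C; AcOH
Reagents that add atoms: water, O
Why: Hydroxide formed from water and carbonate attacks the benzylic carbon of one sulfonyl acrylate unit, and after proton transfer the resulting alcohol 7, as its alkoxide, attacks the benzylic carbon of the other unit in a 6-endo-trig conjugate addition, so that one water molecule supplies both C–O bonds of the ring oxygen. The closest known reaction type is the base-catalysed double oxa-Michael addition of water to divinyl sulfones that gives 1,4-oxathiane 4,4-dioxides, with the oxa-Michael ring closure of the Maitland–Japp pyranone synthesis as the carbonyl-bridged analogue. Each C–O bond can reopen by E1cB retro-Michael cleavage and C3 and C5 epimerize through the sulfonyl ester enolate, so all four new stereocenters (C2, C3, C5, C6) are set under thermodynamic control by the chair that places both aryl groups and both esters equatorial, which is the meso 2,6-cis, 2,3-trans, 5,6-trans isomer. Only the 2,6-cis relation is carried forward, and it should be secure because the trans isomer must hold one aryl group axial, syn to a sulfonyl oxygen. The step also needs ring closure to win over the open diene and over hydroxide attack at the esters: the acyloxy-substituted aryl rings weaken the conjugation that stabilizes the open form and speed conjugate addition, while the substoichiometric weak base and the small excess of water keep hydroxide low and leave the neutral ring as the resting state.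

Step 4
Reactants: 8 dimethyl (2R,3S,5R,6S)-2,6-bis[3,5-dimethoxy-4-(pivaloyloxy)phenyl]-1,4-oxathiane-3,5-dicarboxylate 4,4-dioxide
Product: 11 dimethyl (2R,5S)-2,5-bis[3,5-dimethoxy-4-(pivaloyloxy)phenyl]-2,5-dihydrofuran-3,4-dicarboxylate (cis, meso), via α-chloro sulfone 9 (not isolated), via episulfone 10 (not isolated)
Conditions: LiN(SiMe3)2 (2.1 equiv), THF, −78 °C; C2Cl6 (1.05 equiv), −78 → 0 °C; AcOH
Reagents that add atoms: none
Why: Ramberg–Bäcklund ring contraction in its in-situ halogenation form for α-sulfonyl esters, in which the lithium dianion is chlorinated once at C3 by C2Cl6, the C5 carbanion displaces chloride in a 1,3-elimination to episulfone 10, and cheletropic loss of SO2 leaves the C3=C4 alkene, while the two aryl-bearing stereocenters are untouched and stay cis.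

Step 5
Reactants: 11 dimethyl (2R,5S)-2,5-bis[3,5-dimethoxy-4-(pivaloyloxy)phenyl]-2,5-dihydrofuran-3,4-dicarboxylate
Product: 12 dimethyl (2S,3R,4S,5R)-2,5-bis[3,5-dimethoxy-4-(pivaloyloxy)phenyl]tetrahydrofuran-3,4-dicarboxylate (all-cis, meso)
Conditions: H2 (3 atm), 5% Rh/Al2O3, EtOAc, rt
Reagents that add atoms: none
Why: Heterogeneous syn-hydrogenation of the ester-activated tetrasubstituted alkene, in which the two cis aryl groups block one face so that both hydrogens arrive on the other face and set C3 and C4 with the esters on the aryl side (all-cis), with Rh/Al2O3 chosen for its low tendency to cleave benzylic and allylic C–O bonds.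

Step 6
Reactants: 12 dimethyl (2S,3R,4S,5R)-2,5-bis[3,5-dimethoxy-4-(pivaloyloxy)phenyl]tetrahydrofuran-3,4-dicarboxylate
Product: 13 4,4'-[(2S,3S,4R,5R)-3,4-bis(hydroxymethyl)tetrahydrofuran-2,5-diyl]bis(2,6-dimethoxyphenol) (all-cis, meso; CNP0170897.3)
Conditions: LiAlH4 (6 equiv), THF, 0 °C → rt; aq. potassium sodium tartrate (KNaC4H4O6), pH 7
Reagents that add atoms: none
Why: LiAlH4 reduction of both methyl esters to primary alcohols with concurrent reductive cleavage of both aryl pivalates, where hydride addition should outrun enolization so that C3 and C4 keep their configuration, and the neutral work-up avoids acid-induced epimerization at the benzylic ether carbons.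

Compound list
1 | syringaldehyde (4-hydroxy-3,5-dimethoxybenzaldehyde) | COc1cc(C=O)cc(OC)c1O | starting material
2 | 4-formyl-2,6-dimethoxyphenyl pivalate | COc1cc(C=O)cc(OC)c1OC(=O)C(C)(C)C | intermediate
3 | dimethyl 2,2'-sulfonyldiacetate | COC(=O)CS(=O)(=O)CC(=O)OC | starting material
4 | methyl (2E)-3-[3,5-dimethoxy-4-(pivaloyloxy)phenyl]-2-[(2-methoxy-2-oxoethyl)sulfonyl]prop-2-enoate | COC(=O)CS(=O)(=O)/C(=C/c1cc(OC)c(OC(=O)C(C)(C)C)c(OC)c1)C(=O)OC | intermediate (not isolated)
5 | dimethyl (2E,2'E)-2,2'-sulfonylbis{3-[3,5-dimethoxy-4-(pivaloyloxy)phenyl]prop-2-enoate} | COC(=O)/C(=C\c1cc(OC)c(OC(=O)C(C)(C)C)c(OC)c1)S(=O)(=O)/C(=C/c1cc(OC)c(OC(=O)C(C)(C)C)c(OC)c1)C(=O)OC | intermediate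
6 | water | O | starting material
7 | methyl 3-[3,5-dimethoxy-4-(pivaloyloxy)phenyl]-2-({(1E)-2-[3,5-dimethoxy-4-(pivaloyloxy)phenyl]-1-(methoxycarbonyl)ethenyl}sulfonyl)-3-hydroxypropanoate (equilibrating mixture of diastereomers, sp3 centres not defined) | COC(=O)C(C(O)c1cc(OC)c(OC(=O)C(C)(C)C)c(OC)c1)S(=O)(=O)/C(=C/c1cc(OC)c(OC(=O)C(C)(C)C)c(OC)c1)C(=O)OC | intermediate (not isolated)
8 | dimethyl (2R,3S,5R,6S)-2,6-bis[3,5-dimethoxy-4-(pivaloyloxy)phenyl]-1,4-oxathiane-3,5-dicarboxylate 4,4-dioxide (meso, all-equatorial) | O1[C@H](c2cc(OC)c(OC(=O)C(C)(C)C)c(OC)c2)[C@@H](C(=O)OC)S(=O)(=O)[C@@H](C(=O)OC)[C@@H]1c3cc(OC)c(OC(=O)C(C)(C)C)c(OC)c3 | intermediate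
9 | dimethyl 3-chloro-2,6-bis[3,5-dimethoxy-4-(pivaloyloxy)phenyl]-1,4-oxathiane-3,5-dicarboxylate 4,4-dioxide (2,6-cis; C3 and C5 not defined; present in the flask as its C5 lithium carbanion, drawn neutral) | O1[C@H](c2cc(OC)c(OC(=O)C(C)(C)C)c(OC)c2)C(Cl)(C(=O)OC)S(=O)(=O)C(C(=O)OC)[C@@H]1c3cc(OC)c(OC(=O)C(C)(C)C)c(OC)c3 | intermediate (not isolated)
10 | dimethyl 2,4-bis[3,5-dimethoxy-4-(pivaloyloxy)phenyl]-3-oxa-6-thiabicyclo[3.1.0]hexane-1,5-dicarboxylate 6,6-dioxide (2,4-cis aryl groups; ring fusion cis) | O1[C@H](c2cc(OC)c(OC(=O)C(C)(C)C)c(OC)c2)C4(C(=O)OC)S(=O)(=O)C4(C(=O)OC)[C@@H]1c3cc(OC)c(OC(=O)C(C)(C)C)c(OC)c3 | intermediate (not isolated)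
11 | dimethyl (2R,5S)-2,5-bis[3,5-dimethoxy-4-(pivaloyloxy)phenyl]-2,5-dihydrofuran-3,4-dicarboxylate (cis, meso) | O1[C@H](c2cc(OC)c(OC(=O)C(C)(C)C)c(OC)c2)C(C(=O)OC)=C(C(=O)OC)[C@@H]1c3cc(OC)c(OC(=O)C(C)(C)C)c(OC)c3 | intermediate
12 | dimethyl (2S,3R,4S,5R)-2,5-bis[3,5-dimethoxy-4-(pivaloyloxy)phenyl]tetrahydrofuran-3,4-dicarboxylate (all-cis, meso) | O1[C@H](c2cc(OC)c(OC(=O)C(C)(C)C)c(OC)c2)[C@H](C(=O)OC)[C@H](C(=O)OC)[C@@H]1c3cc(OC)c(OC(=O)C(C)(C)C)c(OC)c3 | intermediate
13 | 4,4'-[(2S,3S,4R,5R)-3,4-bis(hydroxymethyl)tetrahydrofuran-2,5-diyl]bis(2,6-dimethoxyphenol) (all-cis, meso) | COc1cc([C@H]2O[C@@H](c3cc(OC)c(O)c(OC)c3)[C@@H](CO)[C@H]2CO)cc(OC)c1O | target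

Total step count: 6. Longest linear sequence: 6 steps (1 → 13).

Steps most likely to fail

Step 3. The ring closure may not go to completion: the conjugated open diene may remain favoured, hydroxide may attack the ester carbonyls instead of the alkene, the hydroxy intermediate may fragment by retro-aldol loss of aldehyde 2, or the cis relation may erode if much material rests as the ring carbanion. The fallback brings in the ring oxygen through a furan and sets out from aldehyde 2. Roskamp homologation with ethyl diazoacetate and catalytic SnCl2 in CH2Cl2 should give ethyl 3-[3,5-dimethoxy-4-(pivaloyloxy)phenyl]-3-oxopropanoate F1. Oxidative dimerization of its sodium enolate (NaH, then I2, THF) should give diethyl 2,3-bis[3,5-dimethoxy-4-(pivaloyloxy)benzoyl]butanedioate F2. Paal–Knorr cyclodehydration (TsOH, toluene, reflux) should give diethyl 2,5-bis[3,5-dimethoxy-4-(pivaloyloxy)phenyl]furan-3,4-dicarboxylate F3. All-syn hydrogenation of the furan over Rh/Al2O3 in EtOAc under pressure should give diethyl (2S,3R,4S,5R)-2,5-bis[3,5-dimethoxy-4-(pivaloyloxy)phenyl]tetrahydrofuran-3,4-dicarboxylate F4, in which one catalyst face sets all four stereocenters. LiAlH4 under the conditions of step 6 then returns to the route at target 13.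

Step 4. Under strong base the sulfonyl-ester carbanion may expel the ring oxygen by β-elimination before chlorination. The stabilized C5 carbanion may also displace chloride only slowly at the fully substituted C3. In the product, the doubly activated C2/C5 hydrogens may be removed, which would cause double-bond migration or loss of the cis relation. The fallback avoids base in the bond-forming stage and sets out from oxathiane 8. Bromination of both acidic positions (NBS, 2.1 equiv, catalytic Et3N, CH2Cl2, 0 °C) should give dimethyl 3,5-dibromo-2,6-bis[3,5-dimethoxy-4-(pivaloyloxy)phenyl]-1,4-oxathiane-3,5-dicarboxylate 4,4-dioxide F5. PPh3 in THF should then attack one bromine (halophilic displacement), and the carbanion so formed displaces the second bromide in a 1,3-elimination. The episulfone loses SO2 under neutral conditions, and the sequence comes back to the route at dihydrofuran 11.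

Step 5. Hydrogen uptake at the tetrasubstituted alkene may be slow, which would leave time for hydrogenolysis of the allylic, benzylic C–O bonds, for double-bond migration on the metal, or for arene saturation. The fallback reduces first and then uses hydroxyl-directed homogeneous hydrogenation, setting out from dihydrofuran 11. iBu2AlH (excess, CH2Cl2, −78 → 0 °C) should reduce both esters 1,2 and cleave both pivalates to give 4,4'-[(2R,5S)-3,4-bis(hydroxymethyl)-2,5-dihydrofuran-2,5-diyl]bis(2,6-dimethoxyphenol) F6. Hydrogenation of this tetrasubstituted allylic diol with [Ir(cod)(PCy3)(py)]PF6 (cat.), H2 (1 atm) in CH2Cl2/THF should be accelerated by the two hydroxyl groups and should again take place on the face away from the aryl groups. This comes back to the route at target 13.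

Further compounds
F1 | step 3 | ethyl 3-[3,5-dimethoxy-4-(pivaloyloxy)phenyl]-3-oxopropanoate | CCOC(=O)CC(=O)c1cc(OC)c(OC(=O)C(C)(C)C)c(OC)c1
F2 | step 3 | diethyl 2,3-bis[3,5-dimethoxy-4-(pivaloyloxy)benzoyl]butanedioate (mixture of diastereomers) | CCOC(=O)C(C(=O)c1cc(OC)c(OC(=O)C(C)(C)C)c(OC)c1)C(C(=O)OCC)C(=O)c1cc(OC)c(OC(=O)C(C)(C)C)c(OC)c1
F3 | step 3 | diethyl 2,5-bis[3,5-dimethoxy-4-(pivaloyloxy)phenyl]furan-3,4-dicarboxylate | CCOC(=O)c1c(-c2cc(OC)c(OC(=O)C(C)(C)C)c(OC)c2)oc(-c2cc(OC)c(OC(=O)C(C)(C)C)c(OC)c2)c1C(=O)OCC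
F4 | step 3 | diethyl (2S,3R,4S,5R)-2,5-bis[3,5-dimethoxy-4-(pivaloyloxy)phenyl]tetrahydrofuran-3,4-dicarboxylate (all-cis, meso) | O1[C@H](c2cc(OC)c(OC(=O)C(C)(C)C)c(OC)c2)[C@H](C(=O)OCC)[C@H](C(=O)OCC)[C@@H]1c3cc(OC)c(OC(=O)C(C)(C)C)c(OC)c3
F5 | step 4 | dimethyl 3,5-dibromo-2,6-bis[3,5-dimethoxy-4-(pivaloyloxy)phenyl]-1,4-oxathiane-3,5-dicarboxylate 4,4-dioxide (2,6-cis; C3 and C5 not defined) | O1[C@H](c2cc(OC)c(OC(=O)C(C)(C)C)c(OC)c2)C(Br)(C(=O)OC)S(=O)(=O)C(Br)(C(=O)OC)[C@@H]1c3cc(OC)c(OC(=O)C(C)(C)C)c(OC)c3
F6 | step 5 | 4,4'-[(2R,5S)-3,4-bis(hydroxymethyl)-2,5-dihydrofuran-2,5-diyl]bis(2,6-dimethoxyphenol) (cis, meso) | O1[C@H](c2cc(OC)c(O)c(OC)c2)C(CO)=C(CO)[C@@H]1c3cc(OC)c(O)c(OC)c3
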